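## Retrosynthetic overview
- The target is a 2,3-trans dihydroflavonol carrying a normal prenyl group at C-8 and another at C-3′. Both prenyl groups can be traced to allyl groups by olefin cross-metathesis with 2-methyl-2-butene.
- Each allyl group can be placed ortho to a phenol oxygen by an aromatic Claisen [3,3] rearrangement of the 7-O-allyl and 4′-O-allyl ethers.
- Those ethers come from bis-O-allylation of (2R,3R)-aromadendrin, which already contains all three rings and both stereocenters.
- No ring is built. The chromanone ring and the C2/C3 stereocenters come intact from the starting material. The two C–C bonds are formed in one double Claisen step, and the allyl groups are then converted to prenyl groups.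

Assumption: (+)-aromadendrin, (2R,3R)-dihydrokaempferol, is purchased as the chiral starting material. The 7-allyl Claisen is assumed to go mainly to C-8 because the 5-OH is chelated to the C-4 carbonyl.

## Route

**Step 1**
Reactants: **1** (2R,3R)-aromadendrin; **2** allyl bromide
Product: **3** (2R,3R)-7,4′-di-O-allylaromadendrin
Conditions: **2** (2.4 equiv), K2CO3 (2.5 equiv), acetone, reflux, 12 h
Reagents that add atoms: allyl bromide, C=CCBr
Why: Williamson etherification occurs at the acidic 7-OH and 4′-OH. The chelated 5-OH and the secondary 3-OH are not alkylated under K2CO3/acetone, and the mild conditions leave C2 and C3 untouched.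

**Step 2**
Reactants: **3**
Product: **4** (2R,3R)-8,3′-diallylaromadendrin
Conditions: PhNEt2, 200 °C, microwave, sealed tube, N2, 1–2 h
Reagents that add atoms: none
Why: An aromatic Claisen [3,3] rearrangement moves each allyl group from oxygen to the ortho carbon. The 7-O-allyl group goes mainly to C-8, and the 4′-O-allyl group goes to C-3′. The stereocenters are not involved, and neutral, weakly basic PhNEt2 does not enolize C3, so the 2,3-trans configuration is kept.

**Step 3**
Reactants: **4**; **5** 2-methyl-2-butene
Product: **6** Lespedezaflavanone C
Conditions: **5** (about 50 equiv), Hoveyda–Grubbs II (10 mol%), 1,4-benzoquinone (20 mol%), CH2Cl2, 40 °C, sealed tube, 16 h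
Reagents that add atoms: 2-methyl-2-butene, CC=C(C)C (supplies the CMe2 terminus)
Why: Olefin cross-metathesis of each terminal allyl-arene with the trisubstituted alkene gives the prenyl group and releases propene. Benzoquinone suppresses Ru–H isomerization of the allyl group to propenyl. The stereocenters are remote from the reacting alkenes and are unchanged.

## Compound list
1 | (2R,3R)-aromadendrin, (+)-dihydrokaempferol | Oc1ccc([C@H]2Oc3cc(O)cc(O)c3C(=O)[C@@H]2O)cc1 | starting material
2 | allyl bromide | C=CCBr | starting material (reagent)
3 | (2R,3R)-7,4′-di-O-allylaromadendrin | C=CCOc1ccc([C@H]2Oc3cc(OCC=C)cc(O)c3C(=O)[C@@H]2O)cc1 | intermediate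
4 | (2R,3R)-8,3′-diallylaromadendrin | C=CCc1cc([C@H]2Oc3c(CC=C)c(O)cc(O)c3C(=O)[C@@H]2O)ccc1O | intermediate
5 | 2-methyl-2-butene | CC=C(C)C | starting material (reagent)
6 | Lespedezaflavanone C, (2R,3R)-8,3′-diprenylaromadendrin | CC(C)=CCc1cc([C@H]2Oc3c(CC=C(C)C)c(O)cc(O)c3C(=O)[C@@H]2O)ccc1O | target

## Totals
Total steps: 3. Longest linear sequence: 3.

## Three steps most likely to fail
1. **Step 2, double Claisen.** Risks are C6-allyl regioisomer formation, partial racemization or epimerization at high temperature, and oxidation of the dihydroflavonol to the flavonol.
   - Fallback: change the prenylation approach to direct C-prenylation of **1** with prenyl bromide under aqueous Ca(OH)2 or Ba(OH)2 for C-8, accepting separation of regioisomers, with the B-ring prenyl installed separately.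
2. **Step 3, cross-metathesis.** The free polyphenol may poison the Ru catalyst, and isomerization or incomplete conversion of the two allyl groups is possible.
   - Fallback: skip the allyl/metathesis pathway and install the prenyl groups directly by Claisen. Make the aryl 2-methylbut-3-yn-2-yl ethers (3-chloro-3-methylbut-1-yne, CuI, DBU), reduce them with Lindlar H2 to the 1,1-dimethylallyl ethers, and rearrange thermally to the normal prenyl arenes.
3. **Step 1, bis-allylation.** Over-alkylation at the 3-OH or 5-OH, or base-induced C2 ring-opening and epimerization, would give mixtures.
   - Fallback: form the aryl allyl ethers under neutral Pd(0) conditions (allyl ethyl carbonate, Pd(PPh3)4, THF) instead of with base.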